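## Retrosynthetic overview

1. The C5–C6 bond is made last: an enantioselective intramolecular Hosomi–Sakurai allylation (2-substituted allylsilane onto an (E)-enal) closes the 12-membered ring, and O-acetylation follows.
2. C9–C10 and the butenolide come from a vinylogous Mukaiyama aldol of the prenal-derived silyl dienol ether with a ring A 2-formyl enoate, followed by lactonisation.
3. The formyl enoate comes from the enol triflate of the ring A β-keto ester, which is made by a one-carbon ring expansion (diazoacetate insertion with 1,2-shift) of an (R)-3-alkyl-2,2-dimethylcyclopentanone.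
4. The cyclopentanone comes from a copper-catalysed asymmetric conjugate addition/enolate methylation of 2-methylcyclopent-2-enone with an allylsilane Grignard reagent made from 3-methylbut-3-en-1-ol.
5. Ring order: five-membered carbocycle (purchased), six-membered ring A (ring expansion), butenolide, 12-membered ring.

Positions are numbered as in verticillane: C1 (ring-fusion CH), C2, C3, C4(=C20H2), C5, C6 (OAc), C7=C8(C19H3), C9, C10 (lactone O), C11=C12, C13, C14, C15(CH3)2, C18 (lactone C=O on C12). The target is (1R,6S,7E,10R).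

Assumption: the facial sense of the catalyst-controlled steps 3, 8 and 9 is assigned by analogy with the closest reported cases; where a named catalyst enantiomer gives the opposite sense, its mirror image is used.

## Route

Step 1
Reactants: 1 3-methylbut-3-en-1-ol
Product: 4 3-[(trimethylsilyl)methyl]but-3-en-1-ol, via dilithium dianion 2 (not isolated), via bis-silyl compound 3 (not isolated)
Conditions: n-BuLi (2.2 equiv), TMEDA, Et2O–hexane, 0 °C → rt; Me3SiCl, −78 °C → rt; then 1 M H2SO4, THF, rt
Reagents that add atoms: chlorotrimethylsilane C[Si](C)(C)Cl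
Why: Alkoxide-directed allylic lithiation of the methyl group gives a symmetrical 2-substituted allyl anion that is C-silylated, and dilute acid then removes only the O-silyl group (dianion alkylation; no stereocentre).

Step 2
Reactants: 4 3-[(trimethylsilyl)methyl]but-3-en-1-ol
Product: 5 [2-(2-bromoethyl)prop-2-en-1-yl]trimethylsilane
Conditions: CBr4, PPh3, CH2Cl2, 0 °C
Reagents that add atoms: carbon tetrabromide BrC(Br)(Br)Br
Why: Appel bromination of the primary alcohol runs under neutral conditions that leave the acid-sensitive allylsilane intact.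

Step 3
Reactants: 5 [2-(2-bromoethyl)prop-2-en-1-yl]trimethylsilane; 6 2-methylcyclopent-2-en-1-one
Product: 9 (3R)-2,2-dimethyl-3-{3-[(trimethylsilyl)methyl]but-3-en-1-yl}cyclopentan-1-one, via Grignard reagent 7 (not isolated), via magnesium enolate 8 (not isolated)
Conditions: Mg, Et2O, 35 °C; then 6, Cu(OTf)2 (3 mol %), 3-[(2S)-1-hydroxy-4-methylpentan-2-yl]-1-(2,4,6-trimethylphenyl)-4,5-dihydro-1H-imidazol-3-ium hexafluorophosphate (4 mol %), Et2O, −30 °C; then MeI, DMPU, −30 °C → rt
Reagents that add atoms: iodomethane CI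
Why: Copper–NHC-catalysed asymmetric conjugate addition of the alkyl Grignard reagent to the α-methyl enone sets C1 (R) by ligand-controlled facial delivery, and the regiodefined magnesium enolate is then C-methylated at the methyl-bearing carbon (tandem conjugate addition–enolate alkylation) to give the gem-dimethyl carbon C15.

Step 4
Reactants: 9 (3R)-2,2-dimethyl-3-{3-[(trimethylsilyl)methyl]but-3-en-1-yl}cyclopentan-1-one; 10 ethyl diazoacetate
Product: 11 ethyl (4S)-3,3-dimethyl-2-oxo-4-{3-[(trimethylsilyl)methyl]but-3-en-1-yl}cyclohexane-1-carboxylate (keto–enol and C1-epimer mixture)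
Conditions: BF3·OEt2 (1.2 equiv), Et2O, −20 → 0 °C, slow addition of 10
Reagents that add atoms: none
Why: Lewis-acid-promoted diazo ester homologation (Tiffeneau–Demjanov-type ring expansion): the diazo carbon adds to the activated ketone and loss of N2 drives a 1,2-shift of the less substituted ring CH2 rather than the quaternary carbon, which turns the cyclopentanone into ring A with C12 and C18 in place and leaves C1 untouched (its descriptor changes only through the priority rules).

Step 5
Reactants: 11 ethyl (4S)-3,3-dimethyl-2-oxo-4-{3-[(trimethylsilyl)methyl]but-3-en-1-yl}cyclohexane-1-carboxylate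
Product: 13 ethyl (4S)-3,3-dimethyl-2-{[(trifluoromethyl)sulfonyl]oxy}-4-{3-[(trimethylsilyl)methyl]but-3-en-1-yl}cyclohex-1-ene-1-carboxylate, via sodium enolate 12 (not isolated)
Conditions: NaH, THF, 0 °C; then PhNTf2, rt; 1 M HCl work-up
Reagents that add atoms: N-phenylbis(trifluoromethanesulfonimide) O=S(=O)(N(c1ccccc1)S(=O)(=O)C(F)(F)F)C(F)(F)F
Why: O-triflation of the stabilised β-keto ester enolate, which can only form towards C12 because the other α-carbon is quaternary.

Step 6
Reactants: 13 ethyl (4S)-3,3-dimethyl-2-{[(trifluoromethyl)sulfonyl]oxy}-4-{3-[(trimethylsilyl)methyl]but-3-en-1-yl}cyclohex-1-ene-1-carboxylate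
Product: 14 ethyl (4S)-2-formyl-3,3-dimethyl-4-{3-[(trimethylsilyl)methyl]but-3-en-1-yl}cyclohex-1-ene-1-carboxylate
Conditions: Pd(PPh3)4 (5 mol %), CO (3 atm), Bu3SnH (slow addition), LiCl, THF, 50 °C
Reagents that add atoms: carbon monoxide [C-]#[O+]
Why: Palladium-catalysed formylation (reductive carbonylation) of the enol triflate by oxidative addition, CO insertion and hydride transfer from the tin hydride installs the aldehyde carbon C10.

Step 7
Reactants: 15 3-methylbut-2-enal
Product: 16 tert-butyl(dimethyl){[(1E)-3-methylbuta-1,3-dien-1-yl]oxy}silane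
Conditions: TBSOTf, Et3N, Et2O, 0 °C → rt
Reagents that add atoms: tert-butyldimethylsilyl trifluoromethanesulfonate CC(C)(C)[Si](C)(C)OS(=O)(=O)C(F)(F)F
Why: Soft enolisation of the enal by γ-deprotonation gives the (E)-silyl dienol ether, the γ-nucleophile for the vinylogous aldol step.

Step 8
Reactants: 14 ethyl (4S)-2-formyl-3,3-dimethyl-4-{3-[(trimethylsilyl)methyl]but-3-en-1-yl}cyclohex-1-ene-1-carboxylate; 16 tert-butyl(dimethyl){[(1E)-3-methylbuta-1,3-dien-1-yl]oxy}silane
Product: 18 (3R,5S)-4,4-dimethyl-3-[(2E)-2-methyl-4-oxobut-2-en-1-yl]-5-{3-[(trimethylsilyl)methyl]but-3-en-1-yl}-4,5,6,7-tetrahydro-2-benzofuran-1(3H)-one, via hydroxy ester 17 (not isolated)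
Conditions: (4S)-4-(1H-indol-3-ylmethyl)-2-phenyl-3-(4-methylphenylsulfonyl)-1,3,2-oxazaborolidin-5-one (50 mol %), i-PrOH (1.2 equiv), EtCN, −78 °C; then pyridinium p-toluenesulfonate, CH2Cl2, rt
Reagents that add atoms: none
Why: Enantioselective vinylogous Mukaiyama aldol reaction in which the boron Lewis acid binds the aldehyde and exposes its Re face to the γ-carbon of the dienol ether reacting in its s-trans form, which forms C9–C10, sets C10 (R) and the 7E enal, after which the free hydroxyl lactonises onto the cis ester to close the butenolide.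

Step 9
Reactants: 18 (3R,5S)-4,4-dimethyl-3-[(2E)-2-methyl-4-oxobut-2-en-1-yl]-5-{3-[(trimethylsilyl)methyl]but-3-en-1-yl}-4,5,6,7-tetrahydro-2-benzofuran-1(3H)-one
Product: 20 (1R,6S,7E,10R)-6-hydroxyverticilla-4(20),7,11-trien-18,10-olide, via macrocyclic trimethylsilyl ether 19 (not isolated)
Conditions: (S)-3,3′-bis[3,5-bis(trifluoromethyl)phenyl]-1,1′-binaphthalene-2,2′-disulfonimide as its N-SiMe3 derivative (10 mol %), CH2Cl2, −40 → −20 °C, syringe-pump addition of 18 (final 2 mM); then pyridinium p-toluenesulfonate, MeOH, 0 °C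
Reagents that add atoms: none
Why: Proposed new method: an intramolecular, macrocyclising Hosomi–Sakurai allylation under chiral silylium–disulfonimide ion-pair catalysis, in which the N-silyl catalyst silylates the enal oxygen, the terminal carbon of the 2-substituted allylsilane attacks the Si face of the resulting oxocarbenium ion inside the chiral anion pocket to form C5–C6 and the 12-membered ring with C6 (S), and the β-silyl cation hands Me3Si+ back to the anion to regenerate the catalyst and leave the exocyclic methylene; the closest known reaction is the intermolecular disulfonimide-catalysed asymmetric Hosomi–Sakurai reaction of 2-substituted allylsilanes with conjugated aldehydes, which has not been shown intramolecularly or for macrocycle formation.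

Step 10
Reactants: 20 (1R,6S,7E,10R)-6-hydroxyverticilla-4(20),7,11-trien-18,10-olide
Product: 21 (1R,6S,7E,10R)-6-acetoxyverticilla-4(20),7,11-trien-18,10-olide (CNP0289913.1)
Conditions: Ac2O, pyridine, 4-(dimethylamino)pyridine (cat.), CH2Cl2, 0 °C → rt
Reagents that add atoms: acetic anhydride CC(=O)OC(C)=O
Why: Nucleophile-catalysed O-acylation of the secondary alcohol proceeds with retention at C6 and gives the target.

## Compound list

1 | 3-methylbut-3-en-1-ol | C=C(C)CCO | starting material
2 | dilithium dianion of 1 (lithium 3-(lithiomethyl)but-3-en-1-olate) | [Li]CC(=C)CCO[Li] | intermediate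
3 | trimethyl({3-[(trimethylsilyl)methyl]but-3-en-1-yl}oxy)silane | C[Si](C)(C)CC(=C)CCO[Si](C)(C)C | intermediate
4 | 3-[(trimethylsilyl)methyl]but-3-en-1-ol | C[Si](C)(C)CC(=C)CCO | intermediate
5 | [2-(2-bromoethyl)prop-2-en-1-yl]trimethylsilane | C[Si](C)(C)CC(=C)CCBr | intermediate
6 | 2-methylcyclopent-2-en-1-one | CC1=CCCC1=O | starting material
7 | {3-[(trimethylsilyl)methyl]but-3-en-1-yl}magnesium bromide | C[Si](C)(C)CC(=C)CC[Mg]Br | intermediate
8 | bromomagnesium (3R)-2-methyl-3-{3-[(trimethylsilyl)methyl]but-3-en-1-yl}cyclopent-1-en-1-olate | C[Si](C)(C)CC(=C)CC[C@@H]1CCC(O[Mg]Br)=C1C | intermediate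
9 | (3R)-2,2-dimethyl-3-{3-[(trimethylsilyl)methyl]but-3-en-1-yl}cyclopentan-1-one | C[Si](C)(C)CC(=C)CC[C@@H]1CCC(=O)C1(C)C | intermediate
10 | ethyl diazoacetate | CCOC(=O)C=[N+]=[N-] | starting material
11 | ethyl (4S)-3,3-dimethyl-2-oxo-4-{3-[(trimethylsilyl)methyl]but-3-en-1-yl}cyclohexane-1-carboxylate (C1 epimers, keto–enol mixture) | C[Si](C)(C)CC(=C)CC[C@@H]1CCC(C(=O)OCC)C(=O)C1(C)C | intermediate
12 | sodium enolate of 11 (configuration at the side-chain carbon unchanged) | C[Si](C)(C)CC(=C)CC[C@@H]1CCC(C(=O)OCC)=C([O-])C1(C)C.[Na+] | intermediate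
13 | ethyl (4S)-3,3-dimethyl-2-{[(trifluoromethyl)sulfonyl]oxy}-4-{3-[(trimethylsilyl)methyl]but-3-en-1-yl}cyclohex-1-ene-1-carboxylate | C[Si](C)(C)CC(=C)CC[C@@H]1CCC(C(=O)OCC)=C(OS(=O)(=O)C(F)(F)F)C1(C)C | intermediate
14 | ethyl (4S)-2-formyl-3,3-dimethyl-4-{3-[(trimethylsilyl)methyl]but-3-en-1-yl}cyclohex-1-ene-1-carboxylate | C[Si](C)(C)CC(=C)CC[C@@H]1CCC(C(=O)OCC)=C(C=O)C1(C)C | intermediate
15 | 3-methylbut-2-enal | CC(C)=CC=O | starting material
16 | tert-butyl(dimethyl){[(1E)-3-methylbuta-1,3-dien-1-yl]oxy}silane | C=C(C)/C=C/O[Si](C)(C)C(C)(C)C | intermediate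
17 | ethyl (4S)-2-[(1R,3E)-1-hydroxy-3-methyl-5-oxopent-3-en-1-yl]-3,3-dimethyl-4-{3-[(trimethylsilyl)methyl]but-3-en-1-yl}cyclohex-1-ene-1-carboxylate | C[Si](C)(C)CC(=C)CC[C@@H]1CCC(C(=O)OCC)=C([C@H](O)C/C(C)=C/C=O)C1(C)C | intermediate
18 | (3R,5S)-4,4-dimethyl-3-[(2E)-2-methyl-4-oxobut-2-en-1-yl]-5-{3-[(trimethylsilyl)methyl]but-3-en-1-yl}-4,5,6,7-tetrahydro-2-benzofuran-1(3H)-one | C[Si](C)(C)CC(=C)CC[C@@H]1CCC2=C([C@@H](C/C(C)=C/C=O)OC2=O)C1(C)C | intermediate
19 | (1R,6S,7E,10R)-6-(trimethylsilyloxy)verticilla-4(20),7,11-trien-18,10-olide | C=C1CC[C@@H]2CCC3=C([C@@H](C/C(C)=C/[C@@H](O[Si](C)(C)C)C1)OC3=O)C2(C)C | intermediate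
20 | (1R,6S,7E,10R)-6-hydroxyverticilla-4(20),7,11-trien-18,10-olide | C=C1CC[C@@H]2CCC3=C([C@@H](C/C(C)=C/[C@@H](O)C1)OC3=O)C2(C)C | intermediate
21 | (1R,6S,7E,10R)-6-acetoxyverticilla-4(20),7,11-trien-18,10-olide (CNP0289913.1) | C=C1CC[C@@H]2CCC3=C([C@@H](C/C(C)=C/[C@@H](OC(C)=O)C1)OC3=O)C2(C)C | target

## Step count and risks

Total step count: 10. Longest linear sequence: 9 steps (steps 1–6 and 8–10); step 7 is a one-step side branch.

The three steps most likely to fail:

**Step 9 (the new macrocyclisation).** Ring strain in the 12-membered transition state, a mismatched catalyst/substrate preference at C6, or quenching of the silylium catalyst by the lactone could stop it. The fallback uses known chemistry and sets out from 18. Bromodesilylation with N-bromosuccinimide (propylene oxide, CH2Cl2, −78 °C; SE2′ attack of electrophilic bromine on the allylsilane) gives the allylic bromide (3R,5S)-5-[3-(bromomethyl)but-3-en-1-yl]-4,4-dimethyl-3-[(2E)-2-methyl-4-oxobut-2-en-1-yl]-4,5,6,7-tetrahydro-2-benzofuran-1(3H)-one F1. An intramolecular Nozaki–Hiyama–Kishi allylation (CrCl2, THF, 2 mM, rt, with a chiral sulfonamide ligand on chromium if substrate control at C6 is poor) then closes the ring, and the fallback comes back to the route at 20.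

**Step 8 (vinylogous aldol on a hindered, tetrasubstituted enal).** Low reactivity, α- instead of γ-attack, enal E/Z erosion or poor control at C10 are possible. The fallback reverses the roles of nucleophile and electrophile at C9–C10 and sets out from 13 and 16:
- Stille coupling of 13 with (tributylstannyl)methanol (Pd(PPh3)4, LiCl, dioxane, 90 °C) gives ethyl (4S)-2-(hydroxymethyl)-3,3-dimethyl-4-{3-[(trimethylsilyl)methyl]but-3-en-1-yl}cyclohex-1-ene-1-carboxylate F2.
- F2 lactonises in the flask to the butenolide (5S)-4,4-dimethyl-5-{3-[(trimethylsilyl)methyl]but-3-en-1-yl}-4,5,6,7-tetrahydro-2-benzofuran-1(3H)-one F3.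
- Triisopropylsilyl triflate and Et3N convert F3 into the silyloxyfuran {[(5S)-4,4-dimethyl-5-{3-[(trimethylsilyl)methyl]but-3-en-1-yl}-4,5,6,7-tetrahydro-2-benzofuran-1-yl]oxy}tri(propan-2-yl)silane F4.
- N-Bromosuccinimide (THF, −78 °C) turns 16 into (2E)-4-bromo-3-methylbut-2-enal F5.
- γ-Alkylation of F4 with F5 promoted by silver trifluoroacetate (CH2Cl2, −78 °C) forms C9–C10. C10 is then set by approach anti to the pseudo-axial C15 methyl group, and the epimers are separated by chromatography.

The fallback comes back to the route at 18.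

**Step 4 (ring expansion).** The BF3-activated, hindered ketone may be attacked by the internal allylsilane, the allylsilane may be protodesilylated, or the quaternary carbon may migrate. The fallback keeps the ring expansion but avoids any Lewis acid and sets out from 9 and 10. Lithium diisopropylamide (THF, −78 °C) adds lithiated ethyl diazoacetate to the ketone to give the β-hydroxy-α-diazo ester ethyl 2-diazo-2-[(1RS,3R)-1-hydroxy-2,2-dimethyl-3-{3-[(trimethylsilyl)methyl]but-3-en-1-yl}cyclopentyl]acetate F6. Rh2(OAc)4 (1 mol %, CH2Cl2, rt) then converts F6 through the rhodium carbenoid and a 1,2-shift of the ring CH2 into the same β-keto ester, and the fallback comes back to the route at 11.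

## Further compounds

F1 | step 9 | (3R,5S)-5-[3-(bromomethyl)but-3-en-1-yl]-4,4-dimethyl-3-[(2E)-2-methyl-4-oxobut-2-en-1-yl]-4,5,6,7-tetrahydro-2-benzofuran-1(3H)-one | BrCC(=C)CC[C@@H]1CCC2=C([C@@H](C/C(C)=C/C=O)OC2=O)C1(C)C
F2 | step 8 | ethyl (4S)-2-(hydroxymethyl)-3,3-dimethyl-4-{3-[(trimethylsilyl)methyl]but-3-en-1-yl}cyclohex-1-ene-1-carboxylate | C[Si](C)(C)CC(=C)CC[C@@H]1CCC(C(=O)OCC)=C(CO)C1(C)C
F3 | step 8 | (5S)-4,4-dimethyl-5-{3-[(trimethylsilyl)methyl]but-3-en-1-yl}-4,5,6,7-tetrahydro-2-benzofuran-1(3H)-one | C[Si](C)(C)CC(=C)CC[C@@H]1CCC2=C(COC2=O)C1(C)C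
F4 | step 8 | {[(5S)-4,4-dimethyl-5-{3-[(trimethylsilyl)methyl]but-3-en-1-yl}-4,5,6,7-tetrahydro-2-benzofuran-1-yl]oxy}tri(propan-2-yl)silane | C[Si](C)(C)CC(=C)CC[C@@H]1CCc2c(coc2O[Si](C(C)C)(C(C)C)C(C)C)C1(C)C
F5 | step 8 | (2E)-4-bromo-3-methylbut-2-enal | BrC/C(C)=C/C=O
F6 | step 4 | ethyl 2-diazo-2-[(1RS,3R)-1-hydroxy-2,2-dimethyl-3-{3-[(trimethylsilyl)methyl]but-3-en-1-yl}cyclopentyl]acetate | C[Si](C)(C)CC(=C)CC[C@@H]1CCC(O)(C(=[N+]=[N-])C(=O)OCC)C1(C)C
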